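**Retrosynthetic overview** (atoms carry kaurane numbers C1–C20)

- Late stage: the ring D pattern (C15 hydroxyl, C16–C17 epoxide) and the ring A oxidation level (C1 enone, C6 aldehyde) are set on a 6,7-seco lactone that still carries a C16 methyl carbinol, a C12 ketone and silylated C1 and C6 alcohols.
- That lactone is cut at C9–C10 and C20–O: a ring A spiro-epoxide (C10–C20–O) gives a tertiary C10 radical with Cp2TiCl, which adds to C9 of a bicyclo[3.2.1]octenone; the freed C20 hydroxyl closes the lactone on the C7 ester.
- Feature: C8 is the quaternary carbon shared by ring C, ring D and the lactone. Written as a cyclohexa-2,5-dienone (C12 carbonyl) whose C8 carries the C7 ester and the C15–C16(=O)–C17 arm, ring C is achiral, so one C13–C16 bond on one enone arm closes ring D and fixes C8 and C13 together.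
- Key disconnection: C13–C16 by copper hydride conjugate reduction–aldol of that dienone, which comes from benzoic acid and propargyl bromide. Ring A comes from 4,4-dimethylcyclohexanone, with C5 set by rhodium-catalysed alkenylation.
- Ring order: ring C (from the arene), ring D (key step), ring A brought in preformed, lactone ring on fragment union, epoxide last.

Key step: step 5

Assumption: one antipode of the bisphosphine is taken to select the enone arm that leads to the (1R,5R) bicycle; that antipode is identified by a test reaction.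

**Route**

Step 1
Reactants: 1 benzoic acid; 2 propargyl bromide
Product: 4 1-(prop-2-yn-1-yl)cyclohexa-2,5-diene-1-carboxylic acid, via dilithium dienediolate 3 (not isolated)
Conditions: Li, NH3(l), THF, −78 °C; then 2, −78 °C; aq. HCl
Reagents that add atoms: none
Why: Birch reduction of the benzoate gives the cross-conjugated dienediolate 3, which is alkylated at the carboxyl-bearing carbon by 2 (Birch reduction–alkylation), so that C8 becomes quaternary and ring C is left as a 1,4-diene.

Step 2
Reactants: 4 1-(prop-2-yn-1-yl)cyclohexa-2,5-diene-1-carboxylic acid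
Product: 5 methyl 1-(prop-2-yn-1-yl)cyclohexa-2,5-diene-1-carboxylate
Conditions: MeI, K2CO3, DMF, rt
Reagents that add atoms: iodomethane, CI
Why: SN2 O-alkylation of the potassium carboxylate gives the methyl ester (C7) that later serves as the acyl group of the lactone, and no stereocentre is involved.

Step 3
Reactants: 5 methyl 1-(prop-2-yn-1-yl)cyclohexa-2,5-diene-1-carboxylate
Product: 6 methyl 4-oxo-1-(prop-2-yn-1-yl)cyclohexa-2,5-diene-1-carboxylate
Conditions: CrO3, 3,5-dimethylpyrazole, CH2Cl2, −20 °C
Reagents that add atoms: chromium trioxide, O=[Cr](=O)=O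
Why: Allylic oxidation by the CrO3–3,5-dimethylpyrazole complex should attack the doubly allylic C12 methylene far faster than the propargylic CH2, and the resulting cross-conjugated dienone cannot aromatise because C8 is quaternary.

Step 4
Reactants: 6 methyl 4-oxo-1-(prop-2-yn-1-yl)cyclohexa-2,5-diene-1-carboxylate
Product: 7 methyl 4-oxo-1-(2-oxopropyl)cyclohexa-2,5-diene-1-carboxylate
Conditions: Ph3PAuNTf2 (2 mol %), H2O, 1,4-dioxane, 60 °C
Reagents that add atoms: water, O
Why: Gold-catalysed Markovnikov hydration of the terminal alkyne gives the methyl ketone (C16 with C17) under neutral conditions, and it is placed after the oxidation so that the ring alkenes are electron-poor and cannot enter a gold enyne cycloisomerisation.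

Step 5
Reactants: 7 methyl 4-oxo-1-(2-oxopropyl)cyclohexa-2,5-diene-1-carboxylate
Product: 9 methyl (1R,5R,6S)-6-hydroxy-6-methyl-4-oxobicyclo[3.2.1]oct-2-ene-1-carboxylate, via aldol silyl ether 8 (not isolated)
Conditions: Cu(OAc)2 (5 mol %), DTBM-SEGPHOS (5.5 mol %, of the handedness that leads to 9), (EtO)2MeSiH (1.1 equiv), toluene, −20 °C; aq. HCl work-up
Reagents that add atoms: none
Why: The ligated copper hydride formed from Cu(OAc)2, the bisphosphine and the silane delivers hydride to C14 of one enone arm of the achiral dienone, the C13 copper enolate adds to the tethered C16 ketone, and the copper alkoxide is silylated by the silane to turn the catalyst over. This is a copper hydride reductive aldol cyclisation used to desymmetrise a 4,4-disubstituted cyclohexadienone, both being established reaction types. Ring D closes as a 5-(enolexo)-exo-trig aldol that forms C13–C16 and with it the bicyclo[3.2.1]octene. C8 and C13 are fixed together by the choice of arm, which is made by the chiral bisphosphine, and only the cis bridge is possible with a two-atom tether; C16 follows from the chelated transition state that turns the alkoxide oxygen toward the C12 oxygen, and it is erased in step 17. The step needs arm selection, 1,4- over 1,2-reduction and a single turnover: the flat ester and the CH2-linked acetonyl group make the two faces of each β-carbon different enough for the catalyst to tell the arms apart, the doubly activated dienone should be reduced faster than the methyl ketone, and the product enone has its β-carbon C9 next to the quaternary bridgehead and should be spared with 1.1 equivalents of silane at low temperature.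

Step 6
Reactants: 10 4,4-dimethylcyclohexanone
Product: 11 4,4-dimethylcyclohexa-2,5-dien-1-one
Conditions: IBX (3 equiv), DMSO, 80 °C
Reagents that add atoms: none
Why: Twofold IBX dehydrogenation of the ketone through its enol gives the cross-conjugated dienone and stops there because C4 is quaternary.

Step 7
Reactants: 11 4,4-dimethylcyclohexa-2,5-dien-1-one; 12 (E)-2-phenylethenylboronic acid
Product: 13 (R)-4,4-dimethyl-5-[(E)-2-phenylethenyl]cyclohex-2-en-1-one
Conditions: [Rh(OH)((R)-BINAP)]2 (1.5 mol %), 1,4-dioxane/H2O 10:1, 35 °C, 11 in excess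
Reagents that add atoms: none
Why: Hayashi–Miyaura rhodium-catalysed asymmetric 1,4-addition transfers the styryl group to C5 (the two β-carbons are homotopic), the (R)-BINAP ligand selecting the enantioface in the sense established for cyclohexenone to give the (R)-adduct, and an excess of 11 limits a second addition.

Step 8
Reactants: 13 (R)-4,4-dimethyl-5-[(E)-2-phenylethenyl]cyclohex-2-en-1-one
Product: 15 (S)-5-(hydroxymethyl)-4,4-dimethylcyclohex-2-en-1-one, via keto aldehyde 14 (not isolated)
Conditions: O3, CH2Cl2/MeOH, −78 °C; Me2S; then NaBH4, −78 °C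
Reagents that add atoms: ozone, [O-][O+]=O
Why: Ozonolysis cleaves the electron-rich styryl alkene in preference to the electron-poor enone alkene, and the aldehyde 14 is reduced in the same flask at −78 °C, faster than the conjugated ketone and before the C5 hydrogen α to the aldehyde can epimerise.

Step 9
Reactants: 15 (S)-5-(hydroxymethyl)-4,4-dimethylcyclohex-2-en-1-one
Product: 16 (S)-5-[(tert-butyldimethylsilyloxy)methyl]-4,4-dimethylcyclohex-2-en-1-one
Conditions: TBSCl, imidazole, DMF, rt
Reagents that add atoms: tert-butyldimethylsilyl chloride, C[Si](C)(Cl)C(C)(C)C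
Why: Silylation of the primary alcohol with TBSCl and imidazole protects the C6 oxygen for the enolate, radical and oxidation steps that follow.

Step 10
Reactants: 16 (S)-5-[(tert-butyldimethylsilyloxy)methyl]-4,4-dimethylcyclohex-2-en-1-one
Product: 19 (R)-5-[(tert-butyldimethylsilyloxy)methyl]-4,4-dimethyl-6-methylidenecyclohex-2-en-1-one, via Mannich base 17 (not isolated), via trimethylammonium iodide 18 (not isolated)
Conditions: LiN(iPr)2, THF, −78 °C; Me2N=CH2 I; then MeI, CH2Cl2; then aq. NaHCO3
Reagents that add atoms: N,N-dimethylmethyleneiminium iodide, C=[N+](C)C.[I-]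
Why: The kinetic lithium enolate can form only at C10 (C2 is vinylic, C4 quaternary) and undergoes a Mannich reaction with the iminium salt, and quaternisation followed by E1cB loss of trimethylamine gives the exocyclic C10=C20 methylene (Eschenmoser methylenation).

Step 11
Reactants: 19 (R)-5-[(tert-butyldimethylsilyloxy)methyl]-4,4-dimethyl-6-methylidenecyclohex-2-en-1-one
Product: 20 (1S,5R)-5-[(tert-butyldimethylsilyloxy)methyl]-4,4-dimethyl-6-methylidenecyclohex-2-en-1-ol
Conditions: NaBH4, CeCl3·7H2O, MeOH, −78 °C
Reagents that add atoms: none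
Why: Luche 1,2-reduction of the cross-conjugated dienone should deliver hydride anti to the C5 CH2OTBS group, which sits pseudoaxial to avoid allylic strain with the exocyclic methylene, giving the C1 alcohol cis to C6.

Step 12
Reactants: 20 (1S,5R)-5-[(tert-butyldimethylsilyloxy)methyl]-4,4-dimethyl-6-methylidenecyclohex-2-en-1-ol
Product: 21 bis-TBS ether of 20
Conditions: TBSOTf, 2,6-lutidine, CH2Cl2, −78 to 0 °C
Reagents that add atoms: tert-butyldimethylsilyl triflate, C[Si](C)(OS(=O)(=O)C(F)(F)F)C(C)(C)C
Why: TBSOTf with 2,6-lutidine silylates the hindered allylic alcohol, so that no free hydroxyl can direct the peracid in step 13 or interfere with the radical chemistry of step 14.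

Step 13
Reactants: 21 bis-TBS ether of 20
Product: 22 (3R,4S,8S)-4-(tert-butyldimethylsilyloxy)-8-[(tert-butyldimethylsilyloxy)methyl]-7,7-dimethyl-1-oxaspiro[2.5]oct-5-ene
Conditions: mCPBA, NaHCO3, CH2Cl2, 0 °C
Reagents that add atoms: 3-chloroperoxybenzoic acid, OOC(=O)c1cccc(Cl)c1
Why: Prilezhaev epoxidation should take place at the unhindered exocyclic 1,1-disubstituted alkene and not at the ring alkene flanked by the CMe2 and C1–OTBS groups, with oxygen entering anti to the two silyloxy-bearing substituents (the spiro configuration is lost in step 14).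

Step 14
Reactants: 22 ring A spiro-epoxide; 9 bicyclic aldol enone (2 equiv)
Product: 24 coupled lactone (1,6-bis(TBS-oxy)-16-hydroxy-12-oxo-6,7-secokaur-2-en-7,20-olide), via hydroxy ester 23 (not isolated)
Conditions: Cp2TiCl2, Zn dust, THF, rt, slow addition to 22 and 9; aq. HCl; then PPTS, toluene, 70 °C
Reagents that add atoms: none
Why: Cp2TiCl (trivalent titanium) opens the spiro-epoxide by single-electron transfer to the tertiary C10 radical (Nugent–RajanBabu opening), which should add in a Giese reaction to C9 of the enone on the face anti to the C15–C16 bridge and through its own face anti to the C1–OTBS and C5–CH2OTBS groups, a second Cp2TiCl reduces the C11 radical to a titanium enolate, and after protonation the C20 hydroxyl of 23 closes the six-membered lactone onto the C7 ester under the compression of the quaternary carbons C8 and C10.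

Step 15
Reactants: 24 coupled lactone
Product: 25 C12 tosylhydrazone of 24
Conditions: TsNHNH2, AcOH (cat.), EtOH/THF, 50 °C
Reagents that add atoms: 4-methylbenzenesulfonohydrazide, Cc1ccc(cc1)S(=O)(=O)NN
Why: Condensation of tosylhydrazide with the only ketone (C12) gives the hydrazone under mild acid catalysis that leaves the silyl ethers, the lactone and the β-hydroxy ketone array intact.

Step 16
Reactants: 25 C12 tosylhydrazone of 24
Product: 26 C12-deoxy lactone (1,6-bis(TBS-oxy)-16-hydroxy-6,7-secokaur-2-en-7,20-olide)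
Conditions: catecholborane, CHCl3, 0 °C; then NaOAc·3H2O, 60 °C
Reagents that add atoms: none
Why: Hydride transfer from catecholborane to the C=N bond, followed by acetate-induced loss of sulfinate and extrusion of N2 from the diazene (Kabalka modification of the Caglioti reduction), converts C12 into a methylene without touching the lactone, the ring A alkene or the silyl ethers.

Step 17
Reactants: 26 C12-deoxy lactone
Product: 27 exocyclic alkene (1,6-bis(TBS-oxy)-6,7-secokaura-2,16-dien-7,20-olide)
Conditions: SOCl2, pyridine, −40 to 0 °C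
Reagents that add atoms: none
Why: The chlorosulfite of the tertiary alcohol is eliminated by pyridine in an E2 process, and since only the freely rotating C17 methyl can place a hydrogen anti-periplanar to the leaving group in the rigid five-membered ring D, the exocyclic C16=C17 alkene should predominate, the low temperature avoiding a free C16 cation and skeletal rearrangement.

Step 18
Reactants: 27 exocyclic alkene
Product: 28 C15 exo allylic alcohol (hydroxyl on the C14 side of ring D)
Conditions: SeO2 (0.5 equiv), t-BuOOH, CH2Cl2, rt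
Reagents that add atoms: selenium dioxide, O=[Se]=O; tert-butyl hydroperoxide, CC(C)(C)OO
Why: Riley oxidation (ene reaction with SeO2, then [2,3]-sigmatropic shift) should hydroxylate C15, the only allylic position that can lose hydrogen because C13 is a bridgehead, from the exo face of ring D, and any enone formed by over-oxidation converges in step 19.

Step 19
Reactants: 28 C15 exo allylic alcohol
Product: 29 16-en-15-one
Conditions: Dess–Martin periodinane, NaHCO3, CH2Cl2, rt
Reagents that add atoms: none
Why: Dess–Martin oxidation of the allylic alcohol gives the exocyclic enone, which erases the C15 configuration so that it can be reset by hydride delivery.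

Step 20
Reactants: 29 16-en-15-one
Product: 30 C15 endo allylic alcohol (hydroxyl on the C9/C11 side, as in the target)
Conditions: NaBH4, CeCl3·7H2O, MeOH, −78 °C
Reagents that add atoms: none
Why: Luche 1,2-reduction should bring hydride to the C15 carbonyl from the open exo face (the C14 side of the bicyclo[3.2.1]octane), placing the hydroxyl on the endo face as in the target, while the lactone and the silyl ethers are inert.

Step 21
Reactants: 30 C15 endo allylic alcohol
Product: 31 epoxy alcohol (1,6-bis(TBS-oxy)-16,17-epoxy-15-hydroxy-6,7-secokaur-2-en-7,20-olide)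
Conditions: VO(acac)2 (cat.), t-BuOOH, CH2Cl2, 0 °C to rt
Reagents that add atoms: tert-butyl hydroperoxide, CC(C)(C)OO
Why: The vanadium alkoxide of the C15 alcohol delivers the peroxide oxygen to the same face of the C16=C17 alkene (hydroxyl-directed epoxidation), which sets C16 with its oxygen cis to the hydroxyl, and the ring A alkene carries no free hydroxyl and is left alone.

Step 22
Reactants: 31 epoxy alcohol
Product: 32 triol (16,17-epoxy-1,6,15-trihydroxy-6,7-secokaur-2-en-7,20-olide)
Conditions: TBAF, AcOH (1:1), THF, rt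
Reagents that add atoms: none
Why: Fluoride cleaves both TBS ethers, and buffering with acetic acid keeps the freed C1 alkoxide from attacking the lactone or the epoxide.

Step 23
Reactants: 32 triol
Product: 33 ring A enone diol (16,17-epoxy-6,15-dihydroxy-1-oxo-6,7-secokaur-2-en-7,20-olide)
Conditions: MnO2, CH2Cl2, rt
Reagents that add atoms: none
Why: MnO2 oxidises only the allylic C1 alcohol to the enone, since the C15 alcohol is no longer allylic after step 21 and the C6 alcohol is saturated.

Step 24
Reactants: 33 ring A enone diol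
Product: 34 CNP0537841.1
Conditions: TEMPO (cat.), PhI(OAc)2, CH2Cl2, rt
Reagents that add atoms: none
Why: The TEMPO oxoammonium cycle with PhI(OAc)2 should oxidise the primary C6 alcohol to the aldehyde much faster than the hindered secondary C15 alcohol, under neutral conditions that do not epimerise C5, giving 34.

**Compound list** (TBS = tert-butyldimethylsilyl)

1 | benzoic acid | OC(=O)c1ccccc1 | starting material
2 | propargyl bromide | C#CCBr | starting material
3 | dilithium dienediolate of 1,4-dihydrobenzoic acid | [Li+].[Li+].[O-]C([O-])=C1C=CCC=C1 | intermediate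
4 | 1-(prop-2-yn-1-yl)cyclohexa-2,5-diene-1-carboxylic acid | OC(=O)C1(CC#C)C=CCC=C1 | intermediate
5 | methyl 1-(prop-2-yn-1-yl)cyclohexa-2,5-diene-1-carboxylate | COC(=O)C1(CC#C)C=CCC=C1 | intermediate
6 | methyl 4-oxo-1-(prop-2-yn-1-yl)cyclohexa-2,5-diene-1-carboxylate | COC(=O)C1(CC#C)C=CC(=O)C=C1 | intermediate
7 | methyl 4-oxo-1-(2-oxopropyl)cyclohexa-2,5-diene-1-carboxylate | COC(=O)C1(CC(C)=O)C=CC(=O)C=C1 | intermediate
8 | methyl (1R,5R,6S)-6-{[diethoxy(methyl)silyl]oxy}-6-methyl-4-oxobicyclo[3.2.1]oct-2-ene-1-carboxylate | COC(=O)[C@@]12C[C@@H](C(=O)C=C1)[C@@](C)(O[Si](C)(OCC)OCC)C2 | intermediate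
9 | methyl (1R,5R,6S)-6-hydroxy-6-methyl-4-oxobicyclo[3.2.1]oct-2-ene-1-carboxylate | COC(=O)[C@@]12C[C@@H](C(=O)C=C1)[C@@](C)(O)C2 | intermediate
10 | 4,4-dimethylcyclohexanone | CC1(C)CCC(=O)CC1 | starting material
11 | 4,4-dimethylcyclohexa-2,5-dien-1-one | CC1(C)C=CC(=O)C=C1 | intermediate
12 | (E)-2-phenylethenylboronic acid | OB(O)/C=C/c1ccccc1 | starting material
13 | (R)-4,4-dimethyl-5-[(E)-2-phenylethenyl]cyclohex-2-en-1-one | CC1(C)C=CC(=O)C[C@@H]1/C=C/c1ccccc1 | intermediate
14 | (S)-2,2-dimethyl-5-oxocyclohex-3-ene-1-carbaldehyde | CC1(C)C=CC(=O)C[C@@H]1C=O | intermediate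
15 | (S)-5-(hydroxymethyl)-4,4-dimethylcyclohex-2-en-1-one | CC1(C)C=CC(=O)C[C@@H]1CO | intermediate
16 | (S)-5-[(TBS-oxy)methyl]-4,4-dimethylcyclohex-2-en-1-one | CC1(C)C=CC(=O)C[C@@H]1CO[Si](C)(C)C(C)(C)C | intermediate
17 | trans-6-[(dimethylamino)methyl] derivative of 16 (Mannich base) | CC1(C)C=CC(=O)[C@@H](CN(C)C)[C@@H]1CO[Si](C)(C)C(C)(C)C | intermediate
18 | N-methyl ammonium iodide of 17 | CC1(C)C=CC(=O)[C@@H](C[N+](C)(C)C)[C@@H]1CO[Si](C)(C)C(C)(C)C.[I-] | intermediate
19 | (R)-5-[(TBS-oxy)methyl]-4,4-dimethyl-6-methylidenecyclohex-2-en-1-one | CC1(C)C=CC(=O)C(=C)[C@@H]1CO[Si](C)(C)C(C)(C)C | intermediate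
20 | (1S,5R)-5-[(TBS-oxy)methyl]-4,4-dimethyl-6-methylidenecyclohex-2-en-1-ol (hydroxyl cis to the CH2OTBS group) | CC1(C)C=C[C@H](O)C(=C)[C@@H]1CO[Si](C)(C)C(C)(C)C | intermediate
21 | bis-TBS ether of 20 | CC1(C)C=C[C@H](O[Si](C)(C)C(C)(C)C)C(=C)[C@@H]1CO[Si](C)(C)C(C)(C)C | intermediate
22 | (3R,4S,8S)-4-(TBS-oxy)-8-[(TBS-oxy)methyl]-7,7-dimethyl-1-oxaspiro[2.5]oct-5-ene | CC1(C)C=C[C@H](O[Si](C)(C)C(C)(C)C)[C@]2(CO2)[C@@H]1CO[Si](C)(C)C(C)(C)C | intermediate
23 | methyl 1,6-bis(TBS-oxy)-16,20-dihydroxy-12-oxo-6,7-secokaur-2-en-7-oate (C9–C10 joined, C20 hydroxyl free) | COC(=O)[C@@]12C[C@@H](C(=O)C[C@H]1[C@]3(CO)[C@@H](O[Si](C)(C)C(C)(C)C)C=CC(C)(C)[C@H]3CO[Si](C)(C)C(C)(C)C)[C@@](C)(O)C2 | intermediate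
24 | 1,6-bis(TBS-oxy)-16-hydroxy-12-oxo-6,7-secokaur-2-en-7,20-olide | CC1(C)C=C[C@H](O[Si](C)(C)C(C)(C)C)[C@]2(COC(=O)[C@@]34C[C@@H](C(=O)C[C@@H]23)[C@@](C)(O)C4)[C@@H]1CO[Si](C)(C)C(C)(C)C | intermediate
25 | C12 tosylhydrazone of 24 | CC1(C)C=C[C@H](O[Si](C)(C)C(C)(C)C)[C@]2(COC(=O)[C@@]34C[C@@H](C(=NNS(=O)(=O)c5ccc(C)cc5)C[C@@H]23)[C@@](C)(O)C4)[C@@H]1CO[Si](C)(C)C(C)(C)C | intermediate
26 | 1,6-bis(TBS-oxy)-16-hydroxy-6,7-secokaur-2-en-7,20-olide | CC1(C)C=C[C@H](O[Si](C)(C)C(C)(C)C)[C@]2(COC(=O)[C@@]34C[C@@H](CC[C@@H]23)[C@@](C)(O)C4)[C@@H]1CO[Si](C)(C)C(C)(C)C | intermediate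
27 | 1,6-bis(TBS-oxy)-6,7-secokaura-2,16-dien-7,20-olide | CC1(C)C=C[C@H](O[Si](C)(C)C(C)(C)C)[C@]2(COC(=O)[C@@]34C[C@@H](CC[C@@H]23)C(=C)C4)[C@@H]1CO[Si](C)(C)C(C)(C)C | intermediate
28 | 15-hydroxy derivative of 27, hydroxyl exo (C14 side) | CC1(C)C=C[C@H](O[Si](C)(C)C(C)(C)C)[C@]2(COC(=O)[C@@]34C[C@@H](CC[C@@H]23)C(=C)[C@@H]4O)[C@@H]1CO[Si](C)(C)C(C)(C)C | intermediate
29 | 15-oxo derivative of 27 | CC1(C)C=C[C@H](O[Si](C)(C)C(C)(C)C)[C@]2(COC(=O)[C@@]34C[C@@H](CC[C@@H]23)C(=C)C4=O)[C@@H]1CO[Si](C)(C)C(C)(C)C | intermediate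
30 | 15-hydroxy derivative of 27, hydroxyl endo (C9/C11 side) | CC1(C)C=C[C@H](O[Si](C)(C)C(C)(C)C)[C@]2(COC(=O)[C@@]34C[C@@H](CC[C@@H]23)C(=C)[C@H]4O)[C@@H]1CO[Si](C)(C)C(C)(C)C | intermediate
31 | 1,6-bis(TBS-oxy)-16,17-epoxy-15-hydroxy-6,7-secokaur-2-en-7,20-olide | CC1(C)C=C[C@H](O[Si](C)(C)C(C)(C)C)[C@]2(COC(=O)[C@@]34C[C@@H](CC[C@@H]23)[C@]2(CO2)[C@H]4O)[C@@H]1CO[Si](C)(C)C(C)(C)C | intermediate
32 | 16,17-epoxy-1,6,15-trihydroxy-6,7-secokaur-2-en-7,20-olide | CC1(C)C=C[C@H](O)[C@]2(COC(=O)[C@@]34C[C@@H](CC[C@@H]23)[C@]2(CO2)[C@H]4O)[C@@H]1CO | intermediate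
33 | 16,17-epoxy-6,15-dihydroxy-1-oxo-6,7-secokaur-2-en-7,20-olide | CC1(C)C=CC(=O)[C@]2(COC(=O)[C@@]34C[C@@H](CC[C@@H]23)[C@]2(CO2)[C@H]4O)[C@@H]1CO | intermediate
34 | CNP0537841.1 (16,17-epoxy-15-hydroxy-1,6-dioxo-6,7-secokaur-2-en-7,20-olide) | CC1(C)C=CC(=O)[C@]2(COC(=O)[C@@]34C[C@@H](CC[C@@H]23)[C@]2(CO2)[C@H]4O)[C@@H]1C=O | target

**Step count and risks**

Total step count: 24. Longest linear sequence: 19 steps (steps 6–13, then 14–24, from 4,4-dimethylcyclohexanone).

Steps most likely to fail:

1. Step 14. Addition of the hindered tertiary C10 radical to the hindered C9 may be slower than reduction of the radical or of the enone by trivalent titanium, and facial control may erode. Fallback, from 21 back to 24: 21 is dihydroxylated at the exocyclic alkene (OsO4 cat., NMO) to the C10,C20-diol F1, which with 1,1'-thiocarbonyldiimidazole gives the cyclic thionocarbonate F2. With Bu3SnH (syringe pump) and AIBN in benzene at 80 °C in the presence of excess 9, the stannyl radical adds to sulfur and the C10–O bond breaks to the same tertiary radical. This radical adds to C9 in a tin hydride chain Giese reaction, giving the S-stannyl thiocarbonate F3. KF in methanol frees the C20 hydroxyl (23), which is lactonised with PPTS as in step 14 to 24.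

2. Step 5. The catalyst may not discriminate well enough between the two enone arms, because it must read the small difference between the ester face and the acetonyl face; 1,2-reduction of the ketone or a second reduction may also compete. Fallback, from 7 back to 24: the reductive aldol is run with the achiral hydride [(Ph3P)CuH]6 and (EtO)2MeSiH to give racemic material, that is 9 together with ent-9 F4. The mixture is coupled with enantiopure 22 as in step 14. 9 gives 24, while F4 gives the diastereomeric hydroxy ester F5 and from it the diastereomeric lactone F6. F6 is removed by chromatography and the route continues from 24.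

3. Step 7. Insertion at the neopentylic β-carbon may be sluggish, a second addition to the product enone may occur, or the enantioselectivity may be low. Fallback, from 11 back to 15: vinylmagnesium bromide with CuI (cat.) in THF at −40 °C gives the racemic vinyl enone F7 (the enolate formed cannot add a second time). Ozonolysis and NaBH4 as in step 8 give, through the racemic keto aldehyde F8, the racemic alcohol F9. Esterification with (S)-2-methoxy-2-phenylacetic acid (DCC, DMAP) gives the ester of the (S)-alcohol F10 and the ester of the (R)-alcohol F11, which are separated. Methanolysis of F10 (K2CO3, MeOH) returns 15.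

Further compounds
F1 | step 14 | C10,C20-diol from 21 (both hydroxyls anti to the silyloxy substituents) | CC1(C)C=C[C@H](O[Si](C)(C)C(C)(C)C)[C@](O)(CO)[C@@H]1CO[Si](C)(C)C(C)(C)C
F2 | step 14 | cyclic thionocarbonate of F1 | CC1(C)C=C[C@H](O[Si](C)(C)C(C)(C)C)[C@]2(COC(=S)O2)[C@@H]1CO[Si](C)(C)C(C)(C)C
F3 | step 14 | S-tributylstannyl thiocarbonate of 23 at the C20 oxygen | COC(=O)[C@@]12C[C@@H](C(=O)C[C@H]1[C@]3(COC(=O)S[Sn](CCCC)(CCCC)CCCC)[C@@H](O[Si](C)(C)C(C)(C)C)C=CC(C)(C)[C@H]3CO[Si](C)(C)C(C)(C)C)[C@@](C)(O)C2
F4 | step 5 | ent-9, methyl (1S,5S,6R)-6-hydroxy-6-methyl-4-oxobicyclo[3.2.1]oct-2-ene-1-carboxylate | COC(=O)[C@]12C[C@H](C(=O)C=C1)[C@](C)(O)C2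
F5 | step 5 | diastereomer of 23 built from F4 and 22 | COC(=O)[C@]12C[C@H](C(=O)C[C@@H]1[C@]3(CO)[C@@H](O[Si](C)(C)C(C)(C)C)C=CC(C)(C)[C@H]3CO[Si](C)(C)C(C)(C)C)[C@](C)(O)C2
F6 | step 5 | diastereomer of 24 built from F4 and 22 | CC1(C)C=C[C@H](O[Si](C)(C)C(C)(C)C)[C@]2(COC(=O)[C@]34C[C@H](C(=O)C[C@H]23)[C@](C)(O)C4)[C@@H]1CO[Si](C)(C)C(C)(C)C
F7 | step 7 | racemic 5-ethenyl-4,4-dimethylcyclohex-2-en-1-one | CC1(C)C=CC(=O)CC1C=C
F8 | step 7 | racemic 2,2-dimethyl-5-oxocyclohex-3-ene-1-carbaldehyde | CC1(C)C=CC(=O)CC1C=O
F9 | step 7 | racemic 5-(hydroxymethyl)-4,4-dimethylcyclohex-2-en-1-one | CC1(C)C=CC(=O)CC1CO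
F10 | step 7 | (S)-2-methoxy-2-phenylacetate of 15 | CO[C@H](C(=O)OC[C@H]1CC(=O)C=CC1(C)C)c1ccccc1
F11 | step 7 | (S)-2-methoxy-2-phenylacetate of the enantiomer of 15 | CO[C@H](C(=O)OC[C@@H]1CC(=O)C=CC1(C)C)c1ccccc1
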